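**Retrosynthetic overview**

- Target ⇒ (3Z,6R,7S,9Z,12E)-6,7-epoxypentadeca-3,9,12-trien-1-yne + Br⁺ + AcOH. One cascade: bromonium ion on the 12E alkene, oxirane oxygen closes the oxepene at C12, acetate opens the epoxonium ion at C6 with inversion. This is the only ring-forming event of the target and sets C6, C12 and C13.
- cis-Epoxide ⇒ threo C7-hydroxy C6-mesylate (SN2 closure, inversion at C6) ⇒ the same compound with C3≡C4 and C9≡C10 still as alkynes (one-pot double Z-reduction).
- That triyne ⇒ (S,S)-1,2:3,4-diepoxybutane, opened first by a silylbutadiynyl anion (C4–C5), mesylated at O6, then opened by an (E)-hept-4-en-1-ynyl anion (C8–C9). The order of the two openings decides which carbinol is inverted.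
- Diepoxide ⇐ treosulfan (L-tartrate pool, source of C6/C7); heptenyne ⇐ (E)-1-bromopent-2-ene + ethynylmagnesium bromide.
- Ring order: transient oxirane (step 7) → oxepene (step 8) through a bicyclic epoxonium ion; no oxygen protecting group is used.

Assumption: treosulfan (L-threitol 1,4-dimethanesulfonate, a generic drug substance derived from L-tartaric acid) is bought rather than made.

**Route**

Step 1
Reactants: 1 L-threitol 1,4-dimethanesulfonate (treosulfan)
Product: 3 (2S,2'S)-2,2'-bioxirane, via epoxy mesylate 2 (not isolated)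
Conditions: KOH (2.2 equiv), H2O/Et2O, 20 °C
Reagents that add atoms: none
Why: Double intramolecular Williamson etherification (each secondary alkoxide displaces the neighbouring primary mesylate, 3-exo-tet) touches neither carbinol carbon, so the (S,S) configuration of the threitol skeleton is carried into the diepoxide.

Step 2
Reactants: 3 (2S,2'S)-2,2'-bioxirane (3 equiv); 4 1,4-bis(trimethylsilyl)buta-1,3-diyne
Product: 6 (1S)-1-[(2S)-oxiran-2-yl]-6-(trimethylsilyl)hexa-3,5-diyn-1-ol, via lithium diynide 5 (not isolated)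
Conditions: 4, MeLi·LiBr, THF, 0 → 20 °C; then 3, BF3·OEt2, −78 °C; aq. NH4Cl
Reagents that add atoms: none
Why: BF3-promoted alkynylation of an epoxide (Yamaguchi type) at the CH2 terminus of one of the two equivalent oxiranes of the C2-symmetric diepoxide (excess 3 suppresses double opening) forms C4–C5 and leaves C6 and C7 unchanged.

Step 3
Reactants: 6 (1S)-1-[(2S)-oxiran-2-yl]-6-(trimethylsilyl)hexa-3,5-diyn-1-ol
Product: 7 (1S)-1-[(2S)-oxiran-2-yl]-6-(trimethylsilyl)hexa-3,5-diyn-1-yl methanesulfonate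
Conditions: MsCl, Et3N, CH2Cl2, −10 °C
Reagents that add atoms: methanesulfonyl chloride, CS(=O)(=O)Cl
Why: O-Sulfonylation of the only hydroxyl (retention at C6) marks C6 as the carbinol that will later be inverted, which fixes the enantiomer of the cis-epoxide.

Step 4
Reactants: 8 (2E)-1-bromopent-2-ene; 9 ethynylmagnesium bromide
Product: 10 (4E)-hept-4-en-1-yne
Conditions: CuBr·SMe2 (5 mol %), THF, 0 → 40 °C; distillation
Reagents that add atoms: none
Why: Copper-catalysed SN2 coupling of an alkynyl Grignard reagent with a primary allylic bromide takes place at the alpha carbon and keeps the E geometry of the bromide.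

Step 5
Reactants: 7 (1S)-1-[(2S)-oxiran-2-yl]-6-(trimethylsilyl)hexa-3,5-diyn-1-yl methanesulfonate; 10 (4E)-hept-4-en-1-yne
Product: 12 (6S,7S,12E)-7-hydroxy-1-(trimethylsilyl)pentadec-12-ene-1,3,9-triyn-6-yl methanesulfonate, via lithium acetylide 11 (not isolated)
Conditions: 10, n-BuLi, THF, −78 °C; then 7, BF3·OEt2, −78 °C; aq. NH4Cl
Reagents that add atoms: none
Why: A second BF3-promoted epoxide alkynylation at the terminal carbon C8 forms C8–C9 with C7 untouched, the secondary mesylate being inert to the weakly basic alkynyl–BF3 species at −78 °C.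

Step 6
Reactants: 12 (6S,7S,12E)-7-hydroxy-1-(trimethylsilyl)pentadec-12-ene-1,3,9-triyn-6-yl methanesulfonate
Product: 14 (3Z,6S,7S,9Z,12E)-7-hydroxy-1-(trimethylsilyl)pentadeca-3,9,12-trien-1-yn-6-yl methanesulfonate, via trisborylated adduct 13 (not isolated)
Conditions: Cy2BH (3.3 equiv), THF, 0 → 20 °C; then AcOH, 20 °C
Reagents that add atoms: none
Why: Monohydroboration–protonolysis (Zweifel cis-reduction): the hindered dialkylborane adds syn to the two alkyl-flanked triple bonds (C3≡C4 of the silyl diyne and C9≡C10) but not to the silyl-capped alkyne or the E-alkene, and AcOH cleaves each alkenyl C–B bond with retention to give both Z-alkenes.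

Step 7
Reactants: 14 (3Z,6S,7S,9Z,12E)-7-hydroxy-1-(trimethylsilyl)pentadeca-3,9,12-trien-1-yn-6-yl methanesulfonate
Product: 16 (2R,3S)-2-[(2Z)-pent-2-en-4-yn-1-yl]-3-[(2Z,5E)-octa-2,5-dien-1-yl]oxirane, via silylated epoxide 15 (not isolated)
Conditions: K2CO3, MeOH, 0 → 20 °C
Reagents that add atoms: none
Why: The C7 alkoxide displaces the neighbouring C6 mesylate (intramolecular Williamson SN2, inversion at C6) to give the cis (6R,7S) epoxide, and the same methanolic base removes the alkynyl silyl group (protodesilylation).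

Step 8
Reactants: 16 (2R,3S)-2-[(2Z)-pent-2-en-4-yn-1-yl]-3-[(2Z,5E)-octa-2,5-dien-1-yl]oxirane
Product: 19 (1S,3Z)-1-[(2S,7R)-7-[(1S)-1-bromopropyl]-2,3,6,7-tetrahydrooxepin-2-yl]hex-3-en-5-yn-1-yl acetate, via bromonium ion 17 (not isolated), via epoxonium ion 18 (not isolated)
Conditions: NBS (1.05 equiv, slow addition), AcOH (2 equiv), N,N,N',N'-tetramethylguanidine (10 mol %), CH2Cl2 (0.01 M), −20 → 0 °C, dark
Reagents that add atoms: N-bromosuccinimide, O=C1CCC(=O)N1Br; acetic acid, CC(=O)O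
Why: Proposed new method: NBS transfers Br⁺ reversibly to the alkenes, but only the bromonium ion on the C12=C13 E-alkene (17) can be captured in an exo mode by the oxirane oxygen (7-exo attack at C12 anti to Br, helped by the Z-alkene in the tether, whereas capture at C9=C10 would need a strained 5-endo closure), giving epoxonium ion 18, which acetate opens by SN2 at the exocyclic carbon C6 with inversion; the E geometry therefore gives anti C12–O/C13–Br (12R,13S when closure places both ring substituents pseudo-equatorial, i.e. cis-2,7), the oxirane keeps C7 as S and inversion at C6 gives 6S, the closest known reaction type being bromonium-ion-assisted epoxide ring opening with capture of the oxonium ion by an external nucleophile (NBS/AcOH, known for five- and six-membered ethers) and bromonium-initiated epoxide-opening cascades that close bromo-oxepanes.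

**Compound list**

1 | L-threitol 1,4-dimethanesulfonate (treosulfan; (2S,3S)-2,3-dihydroxybutane-1,4-diyl dimethanesulfonate) | CS(=O)(=O)OC[C@H](O)[C@@H](O)COS(C)(=O)=O | starting material
2 | (2S)-2-hydroxy-2-[(2S)-oxiran-2-yl]ethyl methanesulfonate | CS(=O)(=O)OC[C@H](O)[C@@H]1CO1 | intermediate
3 | (2S,2'S)-2,2'-bioxirane ((S,S)-1,2:3,4-diepoxybutane) | C1O[C@@H]1[C@@H]1CO1 | intermediate
4 | 1,4-bis(trimethylsilyl)buta-1,3-diyne | C[Si](C)(C)C#CC#C[Si](C)(C)C | starting material
5 | lithium (trimethylsilyl)buta-1,3-diyn-1-ide | [Li]C#CC#C[Si](C)(C)C | intermediate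
6 | (1S)-1-[(2S)-oxiran-2-yl]-6-(trimethylsilyl)hexa-3,5-diyn-1-ol | C[Si](C)(C)C#CC#CC[C@H](O)[C@@H]1CO1 | intermediate
7 | (1S)-1-[(2S)-oxiran-2-yl]-6-(trimethylsilyl)hexa-3,5-diyn-1-yl methanesulfonate | C[Si](C)(C)C#CC#CC[C@H](OS(C)(=O)=O)[C@@H]1CO1 | intermediate
8 | (2E)-1-bromopent-2-ene | CC/C=C/CBr | starting material
9 | ethynylmagnesium bromide (0.5 M in THF) | C#C[Mg]Br | starting material
10 | (4E)-hept-4-en-1-yne | C#CC/C=C/CC | intermediate
11 | lithium (4E)-hept-4-en-1-yn-1-ide | [Li]C#CC/C=C/CC | intermediate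
12 | (6S,7S,12E)-7-hydroxy-1-(trimethylsilyl)pentadec-12-ene-1,3,9-triyn-6-yl methanesulfonate | C[Si](C)(C)C#CC#CC[C@H](OS(C)(=O)=O)[C@@H](O)CC#CC/C=C/CC | intermediate
13 | (3Z,6S,7S,9Z,12E)-3,10-bis(dicyclohexylboryl)-7-[(dicyclohexylboryl)oxy]-1-(trimethylsilyl)pentadeca-3,9,12-trien-1-yn-6-yl methanesulfonate (C10-boryl isomer drawn; the C9-boryl isomer gives the same product) | C[Si](C)(C)C#C/C(B(C1CCCCC1)C1CCCCC1)=C\C[C@H](OS(C)(=O)=O)[C@@H](OB(C1CCCCC1)C1CCCCC1)C/C=C(/B(C1CCCCC1)C1CCCCC1)C/C=C/CC | intermediate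
14 | (3Z,6S,7S,9Z,12E)-7-hydroxy-1-(trimethylsilyl)pentadeca-3,9,12-trien-1-yn-6-yl methanesulfonate | C[Si](C)(C)C#C/C=C\C[C@H](OS(C)(=O)=O)[C@@H](O)C/C=C\C/C=C/CC | intermediate
15 | (2R,3S)-2-[(2Z)-5-(trimethylsilyl)pent-2-en-4-yn-1-yl]-3-[(2Z,5E)-octa-2,5-dien-1-yl]oxirane | C[Si](C)(C)C#C/C=C\C[C@H]1O[C@H]1C/C=C\C/C=C/CC | intermediate
16 | (2R,3S)-2-[(2Z)-pent-2-en-4-yn-1-yl]-3-[(2Z,5E)-octa-2,5-dien-1-yl]oxirane ((3Z,6R,7S,9Z,12E)-6,7-epoxypentadeca-3,9,12-trien-1-yne) | C#C/C=C\C[C@H]1O[C@H]1C/C=C\C/C=C/CC | intermediate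
17 | (2S,3S)-2-{(2Z)-4-[(2S,3R)-3-[(2Z)-pent-2-en-4-yn-1-yl]oxiran-2-yl]but-2-en-1-yl}-3-ethylbromiran-1-ium (trans 12,13-bromonium ion of 16) | C#C/C=C\C[C@H]1O[C@H]1C/C=C\C[C@@H]1[Br+][C@H]1CC | intermediate
18 | 2-[(1S)-1-bromopropyl]-8-[(2Z)-pent-2-en-4-yn-1-yl]-1-oxoniabicyclo[5.1.0]oct-4-ene (chain numbering: 6R,7S,12R,13S) | C#C/C=C\C[C@H]1[O+]2[C@H]1C/C=C\C[C@@H]2[C@@H](Br)CC | intermediate
19 | (1S,3Z)-1-[(2S,7R)-7-[(1S)-1-bromopropyl]-2,3,6,7-tetrahydrooxepin-2-yl]hex-3-en-5-yn-1-yl acetate | C#C/C=C\C[C@H](OC(C)=O)[C@@H]1CC=CC[C@H]([C@@H](Br)CC)O1 | target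

**Step count**

Total: 8 steps. Longest linear sequence: 7 steps (1 → 3 → 6 → 7 → 12 → 14 → 16 → 19); step 4 is a one-step side branch.

**Steps most likely to fail, and fallbacks**

Step 8 (cascade). Expected failure modes:
- capture of the C9=C10 bromonium ion (3-bromotetrahydrofuran by-products);
- intermolecular bromoacetoxylation before the seven-membered closure;
- opening of 18 at C7 (eight-membered regioisomer);
- formation of the trans-2,7-oxepene.

Fallback: it sets out from 6 and comes back at 19. The ring is closed by a free hydroxyl and the acetate is added afterwards. The hydroxyl of 6 is silylated (TBSCl, imidazole) to give the silyl ether F1. Opening of its oxirane with 11/BF3·OEt2 gives the C7 alcohol F2. Cy2BH then AcOH gives the Z,Z-trienyne alcohol F3. 2,4,4,6-Tetrabromocyclohexa-2,5-dienone in CH2Cl2 closes the ring by direct 7-exo attack of the C7 hydroxyl on the C12=C13 bromonium ion to give the bromo-oxepene silyl ether F4. Tetrabutylammonium fluoride removes both silyl groups to give the alcohol F5, and Ac2O/pyridine gives 19. C6 keeps the configuration of 3 throughout, so no inversion is required.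

Step 6 (double Z-reduction). Expected failure modes: attack of the borane on the silyl alkyne or the E-alkene, incomplete reduction of one triple bond, slow protonolysis.

Fallback: it sets out from 6 and comes back at 14. The two triple bonds are reduced separately, each at a stage where it is the only reducible one. Zinc dust activated with Cu(OAc)2 and AgNO3 in MeOH/H2O reduces only the conjugated alkyl-substituted triple bond of 6 to give the Z-enyne epoxy alcohol F6. MsCl/Et3N gives the mesylate F7. Coupling with 11/BF3·OEt2 gives the dienediyne hydroxy mesylate F8. H2 over Pd on CaCO3 poisoned with Pb(OAc)2 and quinoline then reduces the remaining isolated alkyne to give 14.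

Step 5 (alkynylation beside the mesylate). Expected failure modes: base-induced elimination of the mesylate toward the diyne (C5–H is propargylic), isomerisation of the skipped enyne acetylide, BF3-induced side reactions of the epoxy mesylate.

Fallback: it sets out from 3 and comes back at 12. The order of fragment union is reversed and a temporary silyl ether is used, so that no carbanion meets the mesylate. Opening of 3 with 11/BF3·OEt2 gives the epoxy alcohol F9. TBSCl/imidazole gives the silyl ether F10. Opening with 5/BF3·OEt2 gives the C6 alcohol F11. MsCl/Et3N gives the mesylate F12. HF·pyridine in THF removes only the O-silyl group and gives 12.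

**Further compounds**

F1 | step 8 | tert-butyl(dimethyl){[(1S)-1-[(2S)-oxiran-2-yl]-6-(trimethylsilyl)hexa-3,5-diyn-1-yl]oxy}silane | C[Si](C)(C)C#CC#CC[C@H](O[Si](C)(C)C(C)(C)C)[C@@H]1CO1
F2 | step 8 | (6S,7S,12E)-6-[(tert-butyldimethylsilyl)oxy]-1-(trimethylsilyl)pentadec-12-ene-1,3,9-triyn-7-ol | C[Si](C)(C)C#CC#CC[C@H](O[Si](C)(C)C(C)(C)C)[C@@H](O)CC#CC/C=C/CC
F3 | step 8 | (3Z,6S,7S,9Z,12E)-6-[(tert-butyldimethylsilyl)oxy]-1-(trimethylsilyl)pentadeca-3,9,12-trien-1-yn-7-ol | C[Si](C)(C)C#C/C=C\C[C@H](O[Si](C)(C)C(C)(C)C)[C@@H](O)C/C=C\C/C=C/CC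
F4 | step 8 | tert-butyl{[(1S,3Z)-1-[(2S,7R)-7-[(1S)-1-bromopropyl]-2,3,6,7-tetrahydrooxepin-2-yl]-6-(trimethylsilyl)hex-3-en-5-yn-1-yl]oxy}dimethylsilane | C[Si](C)(C)C#C/C=C\C[C@H](O[Si](C)(C)C(C)(C)C)[C@@H]1CC=CC[C@H]([C@@H](Br)CC)O1
F5 | step 8 | (1S,3Z)-1-[(2S,7R)-7-[(1S)-1-bromopropyl]-2,3,6,7-tetrahydrooxepin-2-yl]hex-3-en-5-yn-1-ol | C#C/C=C\C[C@H](O)[C@@H]1CC=CC[C@H]([C@@H](Br)CC)O1
F6 | step 6 | (1S,3Z)-1-[(2S)-oxiran-2-yl]-6-(trimethylsilyl)hex-3-en-5-yn-1-ol | C[Si](C)(C)C#C/C=C\C[C@H](O)[C@@H]1CO1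
F7 | step 6 | (1S,3Z)-1-[(2S)-oxiran-2-yl]-6-(trimethylsilyl)hex-3-en-5-yn-1-yl methanesulfonate | C[Si](C)(C)C#C/C=C\C[C@H](OS(C)(=O)=O)[C@@H]1CO1
F8 | step 6 | (3Z,6S,7S,12E)-7-hydroxy-1-(trimethylsilyl)pentadeca-3,12-diene-1,9-diyn-6-yl methanesulfonate | C[Si](C)(C)C#C/C=C\C[C@H](OS(C)(=O)=O)[C@@H](O)CC#CC/C=C/CC
F9 | step 5 | (1S,6E)-1-[(2S)-oxiran-2-yl]non-6-en-3-yn-1-ol | CC/C=C/CC#CC[C@H](O)[C@@H]1CO1
F10 | step 5 | tert-butyl(dimethyl){[(1S,6E)-1-[(2S)-oxiran-2-yl]non-6-en-3-yn-1-yl]oxy}silane | CC/C=C/CC#CC[C@H](O[Si](C)(C)C(C)(C)C)[C@@H]1CO1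
F11 | step 5 | (6S,7S,12E)-7-[(tert-butyldimethylsilyl)oxy]-1-(trimethylsilyl)pentadec-12-ene-1,3,9-triyn-6-ol | C[Si](C)(C)C#CC#CC[C@H](O)[C@@H](O[Si](C)(C)C(C)(C)C)CC#CC/C=C/CC
F12 | step 5 | (6S,7S,12E)-7-[(tert-butyldimethylsilyl)oxy]-1-(trimethylsilyl)pentadec-12-ene-1,3,9-triyn-6-yl methanesulfonate | C[Si](C)(C)C#CC#CC[C@H](OS(C)(=O)=O)[C@@H](O[Si](C)(C)C(C)(C)C)CC#CC/C=C/CC
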